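Retrosynthesis: the O7–Si bond of a silyl-protected precursor is cut first, then the C2–C1' bond between ring C and ring B, which leaves a 7-silyloxychromone and a fully decorated ring B arylboronic acid. The boronic acid is traced back through C–B to C–Br, the two C–CH3 bonds of the carbinol, the side-chain C=C, the O–CH3 bond and the aryl–CH2 bond of the prenyl group to a bought bromosalicylaldehyde.
Forward order: ring C is closed first on a bought ring A acetophenone (enaminone, then pyranone); ring B is bought as an arene and decorated in a separate line (prenyl by aromatic Claisen rearrangement, alkenyl carbinol by olefination and methyl addition, boron in place of bromine). The two halves are joined last at C2–C1' and no ring is formed after that.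
Enabling feature: C2 of ring C is the only stereocentre, is benzylic and lies β to the C4 ketone next to O1, so C2–C1' is the bond an aryl–metal makes on adding across C2=C3 of a flat chromone; C2' and C6' of ring B both carry H, so the aryl donor is unhindered.
Stereochemistry: C2 (S) comes from the chiral bisphosphine on rhodium in the conjugate addition (aryl to the Re face of C2); the E alkene comes from the Horner–Wadsworth–Emmons step; all later steps avoid base and strong acid so that C2 cannot scramble by ring opening.

Key step: step 12

Assumption: the (S) antipode of MeO-F12-BIPHEP, (S)-2,2'-bis[bis(3,4,5-trifluorophenyl)phosphino]-6,6'-dimethoxy-1,1'-biphenyl, is taken to deliver the aryl group to the Re face of C2; the sense of induction is to be confirmed in a model run with a simple arylboronic acid and the ligand mirrored if the model gives the (R)-flavanone.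

Step 1
Reactants: 1 2',4'-dihydroxyacetophenone
Product: 2 (E)-1-(2,4-dihydroxyphenyl)-3-(dimethylamino)prop-2-en-1-one
Conditions: Me2NCH(OMe)2 (1.3 equiv), toluene, 90 °C
Reagents that add atoms: N,N-dimethylformamide dimethyl acetal, COC(OC)N(C)C
Why: Enaminone formation by condensation of the acidic acetyl CH3 with the amide acetal adds the carbon that becomes C2 of ring C with loss of two methanol, and the acetal is kept near one equivalent so that the free 4-OH is not methylated.

Step 2
Reactants: 2 (E)-1-(2,4-dihydroxyphenyl)-3-(dimethylamino)prop-2-en-1-one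
Product: 3 7-hydroxychromone (7-hydroxy-4H-chromen-4-one)
Conditions: conc. HCl, CH2Cl2, 40 °C
Reagents that add atoms: none
Why: Acid-promoted enaminone cyclisation: the ortho phenol adds to the protonated vinylogous amide carbon (6-endo oxa-Michael addition) and dimethylamine is expelled, which closes the 4-pyranone ring C.

Step 3
Reactants: 3 7-hydroxychromone
Product: 4 7-(triisopropylsilyloxy)chromone
Conditions: TIPSCl, imidazole, DMF, rt
Reagents that add atoms: chlorotriisopropylsilane, CC(C)[Si](Cl)(C(C)C)C(C)C
Why: Imidazole-mediated silylation of the phenol masks the acidic 7-OH that would quench the hydroxorhodium catalyst, and the bulky silyl ether can be removed at the end by fluoride without acid, base or hydrogen.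

Step 4
Reactants: 5 5-bromosalicylaldehyde (5-bromo-2-hydroxybenzaldehyde); 6 3-chloro-3-methylbut-1-yne
Product: 7 5-bromo-2-[(2-methylbut-3-yn-2-yl)oxy]benzaldehyde
Conditions: CuCl2·2H2O (1 mol%), DBU, MeCN, 0 °C
Reagents that add atoms: none
Why: Copper-catalysed propargylic etherification (a copper acetylide ionises the tertiary chloride and the phenoxide of 5 captures the copper allenylidene at the tertiary carbon), run cold so that the aryl propargyl ether does not go on to a 2,2-dimethylchromene.

Step 5
Reactants: 7 5-bromo-2-[(2-methylbut-3-yn-2-yl)oxy]benzaldehyde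
Product: 8 5-bromo-2-[(2-methylbut-3-en-2-yl)oxy]benzaldehyde
Conditions: H2 (1 atm), Pd/CaCO3 poisoned with Pb(OAc)2 (Lindlar catalyst), quinoline, EtOAc, rt
Reagents that add atoms: none
Why: Lindlar semi-hydrogenation stops at the alkene on the lead- and quinoline-poisoned palladium surface, leaves the aryl bromide and the aldehyde alone and gives the 1,1-dimethylallyl ether needed for the sigmatropic step.

Step 6
Reactants: 8 5-bromo-2-[(2-methylbut-3-en-2-yl)oxy]benzaldehyde
Product: 9 5-bromo-2-hydroxy-3-(3-methylbut-2-en-1-yl)benzaldehyde
Conditions: o-xylene, 135 °C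
Reagents that add atoms: none
Why: Aromatic Claisen rearrangement: the [3,3] shift moves the allyl unit with inversion to C3, the only ortho position bearing H, so the 1,1-dimethylallyl ether becomes a C-prenyl group and tautomerisation restores the phenol, while the para bromine excludes a following Cope shift.

Step 7
Reactants: 9 5-bromo-2-hydroxy-3-(3-methylbut-2-en-1-yl)benzaldehyde
Product: 10 5-bromo-2-methoxy-3-(3-methylbut-2-en-1-yl)benzaldehyde
Conditions: MeI, K2CO3, DMF, 40 °C
Reagents that add atoms: iodomethane, CI
Why: Williamson ether synthesis on the potassium phenoxide; the aldehyde, the aryl bromide and the prenyl alkene are inert to iodomethane and carbonate.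

Step 8
Reactants: 10 5-bromo-2-methoxy-3-(3-methylbut-2-en-1-yl)benzaldehyde; 11 triethyl phosphonoacetate
Product: 12 ethyl (E)-3-[5-bromo-2-methoxy-3-(3-methylbut-2-en-1-yl)phenyl]prop-2-enoate
Conditions: NaH, THF, 0 °C to rt
Reagents that add atoms: none
Why: Horner–Wadsworth–Emmons olefination with the stabilised phosphonate anion, which should give the E-enoate because the addition is reversible and the anti oxaphosphetane collapses preferentially.

Step 9
Reactants: 12 ethyl (E)-3-[5-bromo-2-methoxy-3-(3-methylbut-2-en-1-yl)phenyl]prop-2-enoate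
Product: 14 (E)-4-[5-bromo-2-methoxy-3-(3-methylbut-2-en-1-yl)phenyl]-2-methylbut-3-en-2-ol, via methyl enone 13 (not isolated)
Conditions: MeMgBr (3.5 equiv), THF, −20 to 0 °C; aq. NH4Cl
Reagents that add atoms: methylmagnesium bromide, C[Mg]Br
Why: Double 1,2-addition of a Grignard reagent to an ester: the first equivalent gives enone 13 after loss of ethoxide, the second adds to its carbonyl faster than to the β-carbon, and MeMgBr does not exchange with the aryl bromide, so the E alkene and the bromide are carried through.

Step 10
Reactants: 14 (E)-4-[5-bromo-2-methoxy-3-(3-methylbut-2-en-1-yl)phenyl]-2-methylbut-3-en-2-ol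
Product: 15 (E)-4-[2-methoxy-3-(3-methylbut-2-en-1-yl)-5-(4,4,5,5-tetramethyl-1,3,2-dioxaborolan-2-yl)phenyl]-2-methylbut-3-en-2-ol
Conditions: B2pin2, KOAc, PdCl2(dppf) (3 mol%; dppf = 1,1'-bis(diphenylphosphino)ferrocene), 1,4-dioxane, 85 °C
Reagents that add atoms: bis(pinacolato)diboron, CC1(C)OB(OC1(C)C)B1OC(C)(C)C(C)(C)O1
Why: Miyaura borylation (oxidative addition of C–Br to zerovalent palladium, acetate-assisted transmetalation with the diboron, reductive elimination); the weak base KOAc leaves the free tertiary allylic alcohol and both alkenes untouched and does not promote biaryl coupling.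

Step 11
Reactants: 15 (E)-4-[2-methoxy-3-(3-methylbut-2-en-1-yl)-5-(4,4,5,5-tetramethyl-1,3,2-dioxaborolan-2-yl)phenyl]-2-methylbut-3-en-2-ol
Product: 16 {3-[(E)-3-hydroxy-3-methylbut-1-en-1-yl]-4-methoxy-5-(3-methylbut-2-en-1-yl)phenyl}boronic acid
Conditions: NaIO4, NH4OAc, acetone/H2O (1:1), rt
Reagents that add atoms: water, O
Why: Oxidative cleavage of a pinacol boronate: the ester is in hydrolytic equilibrium with the boronic acid and pinacol, and periodate removes the pinacol irreversibly as acetone at near-neutral pH, so the acid-sensitive tertiary allylic alcohol never meets mineral acid.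

Step 12
Reactants: 4 7-(triisopropylsilyloxy)chromone (1.5 equiv); 16 {3-[(E)-3-hydroxy-3-methylbut-1-en-1-yl]-4-methoxy-5-(3-methylbut-2-en-1-yl)phenyl}boronic acid
Product: 17 (2S)-2-{3-[(E)-3-hydroxy-3-methylbut-1-en-1-yl]-4-methoxy-5-(3-methylbut-2-en-1-yl)phenyl}-7-(triisopropylsilyloxy)-2,3-dihydro-4H-chromen-4-one
Conditions: [Rh(OH)(cod)]2 (2.5 mol%; cod = 1,5-cyclooctadiene), (S)-MeO-F12-BIPHEP (6 mol%), toluene/H2O (10:1), no added base, 30–40 °C
Reagents that add atoms: none
Why: Transmetalation of boronic acid 16 to the hydroxorhodium–bisphosphine complex (monovalent rhodium) gives an aryl–rhodium species that inserts C2=C3 of chromone 4 with the aryl group going to C2, and the resulting oxa-π-allyl rhodium enolate is protonated at C3 by water, which returns the Rh–OH catalyst. The closest known reaction type is the rhodium-catalysed asymmetric 1,4-addition of arylboronic acids to chromones (Hayashi–Miyaura conjugate addition), which gives 2-arylchroman-4-ones directly. No ring is closed: ring C is already present and the C2–C1' bond is the only skeletal bond made. The new stereocentre C2 is controlled by the chiral bisphosphine alone, which shields one face of the flat pyranone so that the aryl group is delivered to the Re face of C2 (O1 > C3 > H), giving 2S. The step needs 1,4- rather than 1,2-regioselectivity, facial selectivity and survival of the enolate without O1–C2 cleavage; the vinylogous-ester polarisation O1–C2=C3–C4=O directs the aryl group to C2, the absence of ortho substituents at C2' and C6' keeps insertion fast, and the base-free medium together with the silylated 7-OH prevents ring opening, over-addition to the C4 ketone and quenching of the Rh–OH species. The prenyl and styrenyl alkenes and the free tertiary alcohol of 16 should be inert to an aryl–rhodium species under these neutral aqueous conditions, and the cheap chromone is used in excess so that the valuable boronic acid is consumed productively.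

Step 13
Reactants: 17 (2S)-2-{3-[(E)-3-hydroxy-3-methylbut-1-en-1-yl]-4-methoxy-5-(3-methylbut-2-en-1-yl)phenyl}-7-(triisopropylsilyloxy)-2,3-dihydro-4H-chromen-4-one
Product: 18 (2S)-7-hydroxy-2-{3-[(E)-3-hydroxy-3-methylbut-1-en-1-yl]-4-methoxy-5-(3-methylbut-2-en-1-yl)phenyl}-2,3-dihydro-4H-chromen-4-one (CNP0222710.1)
Conditions: Bu4NF (1.1 equiv), AcOH (1.1 equiv), THF, 0 °C, short contact
Reagents that add atoms: none
Why: Fluoride-driven cleavage of the aryl silyl ether (Si–F bond formation), buffered with acetic acid so that neither the 7-phenoxide nor a C3 enolate persists and C2 is not lost through retro-oxa-Michael opening.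

Compound list
1 | 2',4'-dihydroxyacetophenone | CC(=O)c1ccc(O)cc1O | starting material
2 | (E)-1-(2,4-dihydroxyphenyl)-3-(dimethylamino)prop-2-en-1-one | CN(C)/C=C/C(=O)c1ccc(O)cc1O | intermediate
3 | 7-hydroxychromone | O=c1ccoc2cc(O)ccc12 | intermediate
4 | 7-(triisopropylsilyloxy)chromone | CC(C)[Si](Oc1ccc2c(c1)occc2=O)(C(C)C)C(C)C | intermediate
5 | 5-bromosalicylaldehyde | O=Cc1cc(Br)ccc1O | starting material
6 | 3-chloro-3-methylbut-1-yne | CC(C)(Cl)C#C | starting material
7 | 5-bromo-2-[(2-methylbut-3-yn-2-yl)oxy]benzaldehyde | O=Cc1cc(Br)ccc1OC(C)(C)C#C | intermediate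
8 | 5-bromo-2-[(2-methylbut-3-en-2-yl)oxy]benzaldehyde | O=Cc1cc(Br)ccc1OC(C)(C)C=C | intermediate
9 | 5-bromo-2-hydroxy-3-(3-methylbut-2-en-1-yl)benzaldehyde | O=Cc1cc(Br)cc(CC=C(C)C)c1O | intermediate
10 | 5-bromo-2-methoxy-3-(3-methylbut-2-en-1-yl)benzaldehyde | COc1c(C=O)cc(Br)cc1CC=C(C)C | intermediate
11 | triethyl phosphonoacetate | CCOC(=O)CP(=O)(OCC)OCC | starting material
12 | ethyl (E)-3-[5-bromo-2-methoxy-3-(3-methylbut-2-en-1-yl)phenyl]prop-2-enoate | CCOC(=O)/C=C/c1cc(Br)cc(CC=C(C)C)c1OC | intermediate
13 | (E)-4-[5-bromo-2-methoxy-3-(3-methylbut-2-en-1-yl)phenyl]but-3-en-2-one (methyl enone, not isolated) | CC(=O)/C=C/c1cc(Br)cc(CC=C(C)C)c1OC | intermediate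
14 | (E)-4-[5-bromo-2-methoxy-3-(3-methylbut-2-en-1-yl)phenyl]-2-methylbut-3-en-2-ol | COc1c(/C=C/C(C)(C)O)cc(Br)cc1CC=C(C)C | intermediate
15 | (E)-4-[2-methoxy-3-(3-methylbut-2-en-1-yl)-5-(4,4,5,5-tetramethyl-1,3,2-dioxaborolan-2-yl)phenyl]-2-methylbut-3-en-2-ol | COc1c(/C=C/C(C)(C)O)cc(B2OC(C)(C)C(C)(C)O2)cc1CC=C(C)C | intermediate
16 | {3-[(E)-3-hydroxy-3-methylbut-1-en-1-yl]-4-methoxy-5-(3-methylbut-2-en-1-yl)phenyl}boronic acid | COc1c(/C=C/C(C)(C)O)cc(B(O)O)cc1CC=C(C)C | intermediate
17 | (2S)-2-{3-[(E)-3-hydroxy-3-methylbut-1-en-1-yl]-4-methoxy-5-(3-methylbut-2-en-1-yl)phenyl}-7-(triisopropylsilyloxy)-2,3-dihydro-4H-chromen-4-one | COc1c(/C=C/C(C)(C)O)cc([C@@H]2CC(=O)c3ccc(O[Si](C(C)C)(C(C)C)C(C)C)cc3O2)cc1CC=C(C)C | intermediate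
18 | (2S)-7-hydroxy-2-{3-[(E)-3-hydroxy-3-methylbut-1-en-1-yl]-4-methoxy-5-(3-methylbut-2-en-1-yl)phenyl}-2,3-dihydro-4H-chromen-4-one (CNP0222710.1) | COc1c(/C=C/C(C)(C)O)cc([C@@H]2CC(=O)c3ccc(O)cc3O2)cc1CC=C(C)C | target

Total step count: 13
Longest linear sequence: 10 steps (steps 4 to 13, from 5-bromosalicylaldehyde 5); the ring A/C branch (steps 1 to 3) joins at step 12.

Steps most likely to fail

Step 12 (key step). The catalyst may discriminate the two faces of the electron-rich 7-silyloxychromone poorly, or the C2 configuration may erode when the rhodium enolate expels the O1 aryloxide and the ring re-closes without control; slow insertion would also let the aryl donor protodeboronate. The fallback gives up catalyst control of C2. It sets out from 4 and 16 and makes the same C2–C1' bond with the ligand-free achiral catalyst [Rh(OH)(cod)]2 in 1,4-dioxane/H2O at 60 °C, where more forcing conditions can be used, to give racemic 7-O-TIPS flavanone F1. The enantiomers would be separated by preparative chromatography on a cellulose tris(3,5-dimethylphenylcarbamate) stationary phase; the (2S) enantiomer is 17, where the route is rejoined. The (2R)-7-O-TIPS flavanone F2 would be returned to F1 with catalytic DBU in toluene (reversible opening of the O1–C2 bond) and recycled.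

Step 6. The tertiary allyl aryl ether may ionise and lose isoprene instead of rearranging, or the product phenol may add to its own prenyl alkene and close a chroman. The fallback installs the prenyl group by cross-coupling instead of sigmatropy. It sets out from 5: ortho-iodination (N-iodosuccinimide, DMF, rt) should give 5-bromo-2-hydroxy-3-iodobenzaldehyde F3, and O-methylation (MeI, K2CO3, DMF) then gives 5-bromo-3-iodo-2-methoxybenzaldehyde F4. A Stille coupling selective for the C–I bond over C–Br with tributyl(3-methylbut-2-en-1-yl)stannane (Pd(PPh3)4, DMF, 80 °C) then joins the route at 10.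

Step 11. The pinacol ester may be cleaved incompletely, or the electron-rich arylboronic acid may protodeboronate or be lost during the oxidative cleavage and isolation. The fallback avoids the pinacol ester altogether. It sets out from 14 and borylates directly with tetrahydroxydiboron (B2(OH)4, Pd(OAc)2, XPhos = 2-dicyclohexylphosphino-2',4',6'-triisopropylbiphenyl, KOAc, EtOH, 80 °C), which delivers 16 in one operation, where the route is rejoined; no new compound is made.

Further compounds
F1 | step 12 | racemic 2-{3-[(E)-3-hydroxy-3-methylbut-1-en-1-yl]-4-methoxy-5-(3-methylbut-2-en-1-yl)phenyl}-7-(triisopropylsilyloxy)-2,3-dihydro-4H-chromen-4-one | COc1c(/C=C/C(C)(C)O)cc(C2CC(=O)c3ccc(O[Si](C(C)C)(C(C)C)C(C)C)cc3O2)cc1CC=C(C)C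
F2 | step 12 | (2R)-2-{3-[(E)-3-hydroxy-3-methylbut-1-en-1-yl]-4-methoxy-5-(3-methylbut-2-en-1-yl)phenyl}-7-(triisopropylsilyloxy)-2,3-dihydro-4H-chromen-4-one | COc1c(/C=C/C(C)(C)O)cc([C@H]2CC(=O)c3ccc(O[Si](C(C)C)(C(C)C)C(C)C)cc3O2)cc1CC=C(C)C
F3 | step 6 | 5-bromo-2-hydroxy-3-iodobenzaldehyde | O=Cc1cc(Br)cc(I)c1O
F4 | step 6 | 5-bromo-3-iodo-2-methoxybenzaldehyde | COc1c(C=O)cc(Br)cc1I
F0 | step 11 | none | none
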